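**Plan**

1. Retrosynthes: the tetrahydrofuran O1–C2 bond is cut first (inverting ring closure of a C2-symmetric 1,4-diol). Next come the two carbinol–aryl bonds (a 1,4-diketone from a bis-thioester), then the central C3–C4 bond (oxidative homocoupling of an arylacetyl imide), then the aryl–CH2 bond of the side chain (Negishi), and last the C2–C3 and O–C2 bonds of each dihydrobenzofuran ([4+1] annulation of an o-quinone methide).
2. Enabling feature: the tetrahydrofuran ring (O1, C2–C5) carries pairwise identical groups, 4-hydroxyphenyl on C2 and C5 and the same (2S,3S)-dihydrobenzofuran-4-yl on C3 and C4. It departs from C2 symmetry only in the configuration at C2 (2,3-cis, 3,4-trans, 4,5-trans), so it maps onto a C2-symmetric 1,4-diol in which inversion at either homotopic benzylic carbinol gives the same ring.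
3. Forward order: the dihydrofuran ring of the benzofuran is built first (step 6), then the acetic acid side chain (steps 7–8), the chain is joined by dimerisation (step 10), the aryl ketones and diol follow (steps 12–13), the tetrahydrofuran ring closes last (step 14), then deprotection (steps 15–16).
4. Stereochemistry: the trans C2/C3 relation of the dihydrobenzofuran comes from the annulation and its absolute sense from separation of diastereomeric oxazolidinone imides (step 9). C3/C4 of the tetrahydrofuran come from the (S)-oxazolidinone in the homocoupling, both carbinols from CBS reduction, and C2 of the tetrahydrofuran from SN2 inversion in the key step.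
5. Protecting groups: benzyl ethers (removed by hydrogenolysis) are used for eight phenols so that no Lewis acid touches the finished, acid-labile 2,3-cis ring. The two carbinol aryl rings carry acetates to disfavour benzylic ionisation.

Key step: step 14

Assumption: the titanium-enolate homocoupling is taken to follow the usual facial sense of this oxazolidinone (bond formation anti to the C4 benzyl group), so the (S)-auxiliary should give the (2S,3S)-succinyl core; racemic intermediates are drawn as their (2S,3S) enantiomer.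

Abbreviation: Ar* = (2S,3S)-6-(benzyloxy)-2-[4-(benzyloxy)phenyl]-3-[3,5-bis(benzyloxy)phenyl]-2,3-dihydro-1-benzofuran-4-yl (trans).

**Route**

Step 1
Reactants: 1 1,3-bis(benzyloxy)-5-bromobenzene
Product: 3 2,4-bis(benzyloxy)-6-bromobenzaldehyde, via iminium salt 2 (not isolated)
Conditions: POCl3, DMF, 0 to 90 °C; then aq. NaOH, 0 °C
Reagents that add atoms: N,N-dimethylformamide CN(C)C=O (formyl carbon); water O (carbonyl oxygen)
Why: Vilsmeier–Haack formylation should take the ring position that is para to one benzyloxy group and ortho to the other (next to bromine), the less hindered of the two activated sites, as is usual for 1-bromo-3,5-dialkoxybenzenes.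

Step 2
Reactants: 3 2,4-bis(benzyloxy)-6-bromobenzaldehyde
Product: 4 4-(benzyloxy)-2-bromo-6-hydroxybenzaldehyde
Conditions: MgBr2·OEt2, toluene/Et2O, reflux; then 1 M HCl
Reagents that add atoms: none
Why: Chelation-controlled debenzylation: magnesium bound to the aldehyde oxygen activates only the ortho benzyl ether towards bromide attack, so the para ether and the aryl bromide should survive.

Step 3
Reactants: 1 1,3-bis(benzyloxy)-5-bromobenzene (second portion), 4 4-(benzyloxy)-2-bromo-6-hydroxybenzaldehyde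
Product: 6 rac-5-(benzyloxy)-2-{[3,5-bis(benzyloxy)phenyl](hydroxy)methyl}-3-bromophenol, via Grignard reagent 5 (not isolated)
Conditions: 1 (2.3 equiv), Mg, THF, 40 °C; then 4, −40 to 0 °C; AcOH quench
Reagents that add atoms: none
Why: Grignard addition to the magnesium phenoxide of the salicylaldehyde (one equivalent of 5 serves as base) should give the racemic benzhydrol, the temperature being kept at or below 0 °C so that the bis-alkoxide does not eliminate to a quinone methide.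

Step 4
Reactants: 6 rac-5-(benzyloxy)-2-{[3,5-bis(benzyloxy)phenyl](hydroxy)methyl}-3-bromophenol
Product: 7 rac-5-(benzyloxy)-2-{[3,5-bis(benzyloxy)phenyl](tosyl)methyl}-3-bromophenol
Conditions: p-TolSO2Na, HCO2H, rt
Reagents that add atoms: sodium p-toluenesulfinate Cc1ccc(cc1)S(=O)[O-].[Na+]
Why: SN1 substitution of the electron-rich ortho-hydroxybenzhydrol by sulfinate (through the benzylic cation or quinone methide) should give a bench-stable sulfone that releases the o-quinone methide under mild base.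

Step 5
Reactants: 8 4-(benzyloxy)benzyl bromide
Product: 9 1-[4-(benzyloxy)benzyl]tetrahydrothiophenium bromide
Conditions: tetrahydrothiophene, acetone, rt
Reagents that add atoms: tetrahydrothiophene C1CCSC1
Why: SN2 S-alkylation of the cyclic sulfide by the benzylic bromide should give the sulfonium salt, which precipitates from acetone.

Step 6
Reactants: 7 rac-5-(benzyloxy)-2-{[3,5-bis(benzyloxy)phenyl](tosyl)methyl}-3-bromophenol, 9 1-[4-(benzyloxy)benzyl]tetrahydrothiophenium bromide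
Product: 11 rac-trans-6-(benzyloxy)-2-[4-(benzyloxy)phenyl]-3-[3,5-bis(benzyloxy)phenyl]-4-bromo-2,3-dihydro-1-benzofuran, via o-quinone methide 10 (not isolated)
Conditions: Cs2CO3, MeCN, 0 °C to rt
Reagents that add atoms: none
Why: Formal [4+1] annulation of an o-quinone methide by a sulfur ylide (Corey–Chaykovsky type): base eliminates sulfinate to give 10, the benzylide adds to its exocyclic carbon, and the phenoxide displaces tetrahydrothiophene 5-exo-tet, the anti betaine and the lower strain of the product favouring the trans-2,3-diaryl ring (racemic).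

Step 7
Reactants: 11 rac-trans-6-(benzyloxy)-2-[4-(benzyloxy)phenyl]-3-[3,5-bis(benzyloxy)phenyl]-4-bromo-2,3-dihydro-1-benzofuran
Product: 12 rac-ethyl 2-(Ar*)acetate
Conditions: BrZnCH2CO2Et, Pd2(dba)3 (cat.), XPhos, THF, 60 °C
Reagents that add atoms: (2-ethoxy-2-oxoethyl)zinc bromide CCOC(=O)C[Zn]Br
Why: Negishi coupling of the aryl bromide and a Reformatsky reagent under nearly neutral conditions should tolerate the single ortho substituent, the benzyl ethers and the benzylic ether of the dihydrobenzofuran.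

Step 8
Reactants: 12 rac-ethyl 2-(Ar*)acetate
Product: 13 rac-2-(Ar*)acetic acid
Conditions: LiOH, THF/MeOH/H2O, 40 °C; then 1 M HCl
Reagents that add atoms: lithium hydroxide [Li+].[OH-] (carboxyl oxygen)
Why: Ester saponification, to which the ring stereocentres (not acidic) and the benzyl ethers are inert.

Step 9
Reactants: 13 rac-2-(Ar*)acetic acid, 14 (S)-4-benzyl-1,3-oxazolidin-2-one
Product: 16 (4S)-4-benzyl-3-[2-(Ar*)acetyl]-1,3-oxazolidin-2-one, via mixed pivalic anhydride 15 (not isolated)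
Conditions: PivCl, Et3N, THF, −20 °C; then 14, LiCl, −20 °C to rt; separation of the two diastereomers on silica
Reagents that add atoms: none
Why: N-Acylation of the oxazolidinone through the mixed anhydride turns the racemic acid into two diastereomeric imides, and their separation is a classical resolution that fixes the (2S,3S) configuration of the dihydrobenzofuran for the rest of the route.

Step 10
Reactants: 16 (4S)-4-benzyl-3-[2-(Ar*)acetyl]-1,3-oxazolidin-2-one (two molecules)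
Product: 17 (4S,4'S)-3,3'-[(2S,3S)-2,3-bis(Ar*)butanedioyl]bis(4-benzyl-1,3-oxazolidin-2-one)
Conditions: TiCl4, Et3N, CH2Cl2, −45 to 0 °C
Reagents that add atoms: none
Why: Oxidative homocoupling of the chelated titanium (Z)-enolate of an N-arylacetyl oxazolidinone (Ti(IV) to Ti(III) electron transfer, then C–C coupling), in which each new stereocentre forms on the enolate face remote from the C4 benzyl group, so that the (S)-auxiliary should give the C2-symmetric (2S,3S) core.

Step 11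
Reactants: 17 (4S,4'S)-3,3'-[(2S,3S)-2,3-bis(Ar*)butanedioyl]bis(4-benzyl-1,3-oxazolidin-2-one)
Product: 18 S,S'-diethyl (2S,3S)-2,3-bis(Ar*)butanebis(thioate)
Conditions: EtSH, n-BuLi, THF, 0 °C; AcOH quench
Reagents that add atoms: ethanethiol CCS (as its lithium salt)
Why: Thiolate transacylation cleaves the exocyclic acyl–nitrogen bond of hindered acyl oxazolidinones, and the weakly basic thiolate should leave the α-aryl stereocentres untouched while the auxiliary is recovered.

Step 12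
Reactants: 18 S,S'-diethyl (2S,3S)-2,3-bis(Ar*)butanebis(thioate), 19 4-acetoxyphenylboronic acid
Product: 20 (2S,3S)-1,4-bis(4-acetoxyphenyl)-2,3-bis(Ar*)butane-1,4-dione
Conditions: 19 (3 equiv), Pd2(dba)3 (cat.), P(2-furyl)3, CuTC, THF, 50 °C
Reagents that add atoms: none
Why: Liebeskind–Srogl ketone synthesis runs without base, so the epimerisable α-centres and the aryl acetates should survive and the two acetoxyphenyl ketones arrive with the protecting group needed for the key step already in place.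

Step 13
Reactants: 20 (2S,3S)-1,4-bis(4-acetoxyphenyl)-2,3-bis(Ar*)butane-1,4-dione
Product: 21 (1R,2S,3S,4R)-1,4-bis(4-acetoxyphenyl)-2,3-bis(Ar*)butane-1,4-diol
Conditions: Me-CBS (enantiomer that gives the (1R,4R) diol), BH3·SMe2, THF, −20 °C; then MeOH
Reagents that add atoms: none
Why: Corey–Bakshi–Shibata reduction delivers hydride under catalyst control to the same face of both aryl ketones (aryl as the large group, the appropriate catalyst enantiomer setting R at both carbinols) while borane spares the aryl acetates at low temperature; any leakage to the (1S,4S) C2-symmetric diol is harmless because it converges on the same ring in step 14.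

Step 14
Reactants: 21 (1R,2S,3S,4R)-1,4-bis(4-acetoxyphenyl)-2,3-bis(Ar*)butane-1,4-diol
Product: 23 (2S,3S,4S,5R)-2,5-bis(4-acetoxyphenyl)-3,4-bis(Ar*)tetrahydrofuran, via monomesylate 22 (not isolated)
Conditions: Ms2O (1.05 equiv), Et3N, CH2Cl2, −40 to 0 °C
Reagents that add atoms: none
Why: Sulfene-type O-sulfonylation of either of the two homotopic benzylic hydroxyls gives one monomesylate, and the remaining hydroxyl displaces the mesylate intramolecularly by SN2 while Et3N takes up the acid. The closest known reaction type is the sulfonate-mediated (or Mitsunobu) cyclodehydration of 1,4-diaryl-butane-1,4-diols to 2,5-diaryltetrahydrofurans used for tetrahydrofuran lignans. The one ring formed, the tetrahydrofuran, closes 5-exo-tet through the O–C2 bond. The only stereocentre that changes is C2, set by backside attack (R carbinol to S ring carbon), which places its aryl group cis to the C3 substituent while C3, C4 and C5 keep their configuration (3,4-trans, 4,5-trans). The step needs SN2 to outrun ionisation, which would give the all-trans ring; the acetoxy groups on the carbinol aryl rings (a benzylic cation no better than that of an unsubstituted phenyl), the non-acidic chloride-free medium at low temperature and the fast five-membered closure should secure this. Because the diol is C2-symmetric, no selection between the two hydroxyls is required.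

Step 15
Reactants: 23 (2S,3S,4S,5R)-2,5-bis(4-acetoxyphenyl)-3,4-bis(Ar*)tetrahydrofuran
Product: 24 (2S,3S,4S,5R)-2,5-bis(4-hydroxyphenyl)-3,4-bis(Ar*)tetrahydrofuran
Conditions: K2CO3 (cat.), MeOH/THF, 0 °C to rt
Reagents that add atoms: none
Why: Base-catalysed transesterification (Zemplén type) removes the two aryl acetates under conditions too mild to open the benzylic ethers or epimerise C2.

Step 16
Reactants: 24 (2S,3S,4S,5R)-2,5-bis(4-hydroxyphenyl)-3,4-bis(Ar*)tetrahydrofuran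
Product: 25 target CNP0270490.1
Conditions: H2 (1 atm), Pd/C, THF/MeOH, rt
Reagents that add atoms: none
Why: Neutral catalytic hydrogenolysis cleaves the eight aryl benzyl ethers much faster than the hindered cyclic benzylic C–O bonds of the tetrahydrofuran and dihydrobenzofurans, so the acid-labile 2,3-cis centre should not be disturbed.

**Compound list**

1 | 1,3-bis(benzyloxy)-5-bromobenzene | Brc1cc(OCc2ccccc2)cc(OCc2ccccc2)c1 | starting material
2 | N-[2,4-bis(benzyloxy)-6-bromobenzylidene]-N-methylmethanaminium chloride | C[N+](C)=Cc1c(Br)cc(OCc2ccccc2)cc1OCc1ccccc1.[Cl-] | intermediate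
3 | 2,4-bis(benzyloxy)-6-bromobenzaldehyde | O=Cc1c(Br)cc(OCc2ccccc2)cc1OCc1ccccc1 | intermediate
4 | 4-(benzyloxy)-2-bromo-6-hydroxybenzaldehyde | O=Cc1c(O)cc(OCc2ccccc2)cc1Br | intermediate
5 | [3,5-bis(benzyloxy)phenyl]magnesium bromide | Br[Mg]c1cc(OCc2ccccc2)cc(OCc2ccccc2)c1 | intermediate
6 | rac-5-(benzyloxy)-2-{[3,5-bis(benzyloxy)phenyl](hydroxy)methyl}-3-bromophenol | OC(c1cc(OCc2ccccc2)cc(OCc2ccccc2)c1)c1c(O)cc(OCc2ccccc2)cc1Br | intermediate
7 | rac-5-(benzyloxy)-2-{[3,5-bis(benzyloxy)phenyl](tosyl)methyl}-3-bromophenol | Cc1ccc(cc1)S(=O)(=O)C(c1cc(OCc2ccccc2)cc(OCc2ccccc2)c1)c1c(O)cc(OCc2ccccc2)cc1Br | intermediate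
8 | 4-(benzyloxy)benzyl bromide | BrCc1ccc(OCc2ccccc2)cc1 | starting material
9 | 1-[4-(benzyloxy)benzyl]tetrahydrothiophenium bromide | [Br-].c1ccc(COc2ccc(C[S+]3CCCC3)cc2)cc1 | intermediate
10 | 3-(benzyloxy)-6-[3,5-bis(benzyloxy)benzylidene]-5-bromocyclohexa-2,4-dien-1-one | O=C1C=C(OCc2ccccc2)C=C(Br)C1=Cc1cc(OCc2ccccc2)cc(OCc2ccccc2)c1 | intermediate
11 | rac-trans-6-(benzyloxy)-2-[4-(benzyloxy)phenyl]-3-[3,5-bis(benzyloxy)phenyl]-4-bromo-2,3-dihydro-1-benzofuran (racemic; 2S,3S drawn) | C(c1ccccc1)Oc1ccc(cc1)[C@H]2Oc3cc(OCc4ccccc4)cc(Br)c3[C@@H]2c2cc(OCc3ccccc3)cc(OCc3ccccc3)c2 | intermediate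
12 | rac-ethyl 2-(Ar*)acetate (racemic; 2S,3S drawn) | C(c1ccccc1)Oc1ccc(cc1)[C@H]2Oc3cc(OCc4ccccc4)cc(CC(=O)OCC)c3[C@@H]2c2cc(OCc3ccccc3)cc(OCc3ccccc3)c2 | intermediate
13 | rac-2-(Ar*)acetic acid (racemic; 2S,3S drawn) | C(c1ccccc1)Oc1ccc(cc1)[C@H]2Oc3cc(OCc4ccccc4)cc(CC(O)=O)c3[C@@H]2c2cc(OCc3ccccc3)cc(OCc3ccccc3)c2 | intermediate
14 | (S)-4-benzyl-1,3-oxazolidin-2-one | O=C1N[C@@H](Cc2ccccc2)CO1 | starting material
15 | rac-2-(Ar*)acetic pivalic anhydride (racemic; 2S,3S drawn) | C(c1ccccc1)Oc1ccc(cc1)[C@H]2Oc3cc(OCc4ccccc4)cc(CC(=O)OC(=O)C(C)(C)C)c3[C@@H]2c2cc(OCc3ccccc3)cc(OCc3ccccc3)c2 | intermediate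
16 | (4S)-4-benzyl-3-[2-(Ar*)acetyl]-1,3-oxazolidin-2-one | C(c1ccccc1)Oc1ccc(cc1)[C@H]2Oc3cc(OCc4ccccc4)cc(CC(=O)N1[C@@H](Cc4ccccc4)COC1=O)c3[C@@H]2c2cc(OCc3ccccc3)cc(OCc3ccccc3)c2 | intermediate
17 | (4S,4'S)-3,3'-[(2S,3S)-2,3-bis(Ar*)butanedioyl]bis(4-benzyl-1,3-oxazolidin-2-one) | C(c1ccccc1)Oc1ccc(cc1)[C@H]2Oc3cc(OCc4ccccc4)cc([C@@H](C(=O)N1[C@@H](Cc4ccccc4)COC1=O)[C@@H](c5cc(OCc7ccccc7)cc6c5[C@H](c5cc(OCc7ccccc7)cc(OCc7ccccc7)c5)[C@@H](c5ccc(OCc7ccccc7)cc5)O6)C(=O)N1[C@@H](Cc4ccccc4)COC1=O)c3[C@@H]2c2cc(OCc3ccccc3)cc(OCc3ccccc3)c2 | intermediate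
18 | S,S'-diethyl (2S,3S)-2,3-bis(Ar*)butanebis(thioate) | C(c1ccccc1)Oc1ccc(cc1)[C@H]2Oc3cc(OCc4ccccc4)cc([C@@H](C(=O)SCC)[C@@H](c5cc(OCc7ccccc7)cc6c5[C@H](c5cc(OCc7ccccc7)cc(OCc7ccccc7)c5)[C@@H](c5ccc(OCc7ccccc7)cc5)O6)C(=O)SCC)c3[C@@H]2c2cc(OCc3ccccc3)cc(OCc3ccccc3)c2 | intermediate
19 | 4-acetoxyphenylboronic acid | CC(=O)Oc1ccc(cc1)B(O)O | starting material
20 | (2S,3S)-1,4-bis(4-acetoxyphenyl)-2,3-bis(Ar*)butane-1,4-dione | C(c1ccccc1)Oc1ccc(cc1)[C@H]2Oc3cc(OCc4ccccc4)cc([C@@H](C(=O)c1ccc(OC(C)=O)cc1)[C@@H](c5cc(OCc7ccccc7)cc6c5[C@H](c5cc(OCc7ccccc7)cc(OCc7ccccc7)c5)[C@@H](c5ccc(OCc7ccccc7)cc5)O6)C(=O)c1ccc(OC(C)=O)cc1)c3[C@@H]2c2cc(OCc3ccccc3)cc(OCc3ccccc3)c2 | intermediate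
21 | (1R,2S,3S,4R)-1,4-bis(4-acetoxyphenyl)-2,3-bis(Ar*)butane-1,4-diol | C(c1ccccc1)Oc1ccc(cc1)[C@H]2Oc3cc(OCc4ccccc4)cc([C@@H]([C@@H](O)c1ccc(OC(C)=O)cc1)[C@@H](c5cc(OCc7ccccc7)cc6c5[C@H](c5cc(OCc7ccccc7)cc(OCc7ccccc7)c5)[C@@H](c5ccc(OCc7ccccc7)cc5)O6)[C@H](c1ccc(OC(C)=O)cc1)O)c3[C@@H]2c2cc(OCc3ccccc3)cc(OCc3ccccc3)c2 | intermediate
22 | (1R,2S,3S,4R)-1,4-bis(4-acetoxyphenyl)-4-hydroxy-2,3-bis(Ar*)butyl methanesulfonate | C(c1ccccc1)Oc1ccc(cc1)[C@H]2Oc3cc(OCc4ccccc4)cc([C@@H]([C@@H](OS(C)(=O)=O)c1ccc(OC(C)=O)cc1)[C@@H](c5cc(OCc7ccccc7)cc6c5[C@H](c5cc(OCc7ccccc7)cc(OCc7ccccc7)c5)[C@@H](c5ccc(OCc7ccccc7)cc5)O6)[C@H](c1ccc(OC(C)=O)cc1)O)c3[C@@H]2c2cc(OCc3ccccc3)cc(OCc3ccccc3)c2 | intermediate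
23 | (2S,3S,4S,5R)-2,5-bis(4-acetoxyphenyl)-3,4-bis(Ar*)tetrahydrofuran | C(c1ccccc1)Oc1ccc(cc1)[C@H]2Oc3cc(OCc4ccccc4)cc([C@@H]8[C@@H](c5cc(OCc7ccccc7)cc6c5[C@H](c5cc(OCc7ccccc7)cc(OCc7ccccc7)c5)[C@@H](c5ccc(OCc7ccccc7)cc5)O6)[C@H](c1ccc(OC(C)=O)cc1)O[C@@H]8c1ccc(OC(C)=O)cc1)c3[C@@H]2c2cc(OCc3ccccc3)cc(OCc3ccccc3)c2 | intermediate
24 | (2S,3S,4S,5R)-2,5-bis(4-hydroxyphenyl)-3,4-bis(Ar*)tetrahydrofuran | C(c1ccccc1)Oc1ccc(cc1)[C@H]2Oc3cc(OCc4ccccc4)cc([C@@H]8[C@@H](c5cc(OCc7ccccc7)cc6c5[C@H](c5cc(OCc7ccccc7)cc(OCc7ccccc7)c5)[C@@H](c5ccc(OCc7ccccc7)cc5)O6)[C@H](c1ccc(O)cc1)O[C@@H]8c1ccc(O)cc1)c3[C@@H]2c2cc(OCc3ccccc3)cc(OCc3ccccc3)c2 | intermediate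
25 | target CNP0270490.1, tetrahydrofuran (2S,3S,4S,5R), both dihydrobenzofurans (2S,3S) | Oc1ccc([C@H]2Oc3cc(O)cc([C@@H]4[C@@H](c5cc(O)cc6c5[C@H](c5cc(O)cc(O)c5)[C@@H](c5ccc(O)cc5)O6)[C@H](c5ccc(O)cc5)O[C@@H]4c4ccc(O)cc4)c3[C@@H]2c2cc(O)cc(O)c2)cc1 | target

**Summary**

Total step count: 16.
Longest linear sequence: 15 steps (1 to 25 through steps 1–4 and 6–16; step 5 is a one-step side branch).

**Steps most likely to fail**

Step 10 (homocoupling). The C–C bond formation between two very hindered titanium enolate centres may be too slow, and the Lewis acid may ionise the benzylic C–O bond of the dihydrobenzofuran or erode facial selectivity. The fallback sets out from imide 16 and returns at bis-thioester 18; it couples a much smaller nucleophile without Lewis acid. LiOH/H2O2 removes the auxiliary from 16 to give the enantiopure (2S,3S)-2-(Ar*)acetic acid F1. Its dilithium enediolate (LDA, THF, −78 to 0 °C) is oxidised by iodine, a coupling of carboxylic acid dianions known to favour the C2-symmetric isomers; the (2S,3S)-2,3-bis(Ar*)butanedioic acid F2 is separated from its diastereomers. EDC, EtSH and DMAP then convert F2 into 18.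

Step 12 (ketone synthesis). Oxidative addition and transmetalation at the two neopentyl-like thioesters may stall after one coupling or lead to decarbonylation. The fallback sets out from 18 and returns at diketone 20; it uses acyl substitution by a Grignard reagent. MeONHMe·HCl/i-PrMgCl (THF, −20 °C) converts 18 into the bis(N-methoxy-N-methylamide) F3. 4-(tert-Butyldimethylsilyloxy)phenylmagnesium bromide adds to F3 to give the bis(silyloxyphenyl) diketone F4. Buffered fluoride (HF·pyridine) frees the bis(4-hydroxyphenyl) diketone F5, and Ac2O/pyridine acetylates it to 20.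

Step 14 (key step). Ionisation of the benzylic mesylate (SN1 leakage towards the all-trans ring), elimination towards the stilbene, or double mesylation may compete with the SN2 closure. The fallback sets out from diol 21 and returns at tetrahydrofuran 23; the O–C2 bond is made by hemiketalisation and C2 is set by hydride delivery, as practised for 2,3-cis tetrahydrofuran lignans. MnO2 (CH2Cl2) oxidises one benzylic carbinol of 21, and the hydroxy ketone closes to the cyclic hemiketal (3S,4S,5R)-2,5-bis(4-acetoxyphenyl)-3,4-bis(Ar*)tetrahydrofuran-2-ol F6 (over-oxidation only returns 20). Et3SiH/BF3·OEt2 (CH2Cl2, −78 °C) reduces the derived oxocarbenium ion anti to the C3 substituent, which should give the 2,3-cis ring of 23.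

Further compounds
F1 | step 10 | (2S,3S)-2-(Ar*)acetic acid, single enantiomer | C(c1ccccc1)Oc1ccc(cc1)[C@H]2Oc3cc(OCc4ccccc4)cc(CC(O)=O)c3[C@@H]2c2cc(OCc3ccccc3)cc(OCc3ccccc3)c2
F2 | step 10 | (2S,3S)-2,3-bis(Ar*)butanedioic acid | C(c1ccccc1)Oc1ccc(cc1)[C@H]2Oc3cc(OCc4ccccc4)cc([C@@H](C(O)=O)[C@@H](c5cc(OCc7ccccc7)cc6c5[C@H](c5cc(OCc7ccccc7)cc(OCc7ccccc7)c5)[C@@H](c5ccc(OCc7ccccc7)cc5)O6)C(O)=O)c3[C@@H]2c2cc(OCc3ccccc3)cc(OCc3ccccc3)c2
F3 | step 12 | (2S,3S)-N,N'-dimethoxy-N,N'-dimethyl-2,3-bis(Ar*)butanediamide | C(c1ccccc1)Oc1ccc(cc1)[C@H]2Oc3cc(OCc4ccccc4)cc([C@@H](C(=O)N(C)OC)[C@@H](c5cc(OCc7ccccc7)cc6c5[C@H](c5cc(OCc7ccccc7)cc(OCc7ccccc7)c5)[C@@H](c5ccc(OCc7ccccc7)cc5)O6)C(=O)N(C)OC)c3[C@@H]2c2cc(OCc3ccccc3)cc(OCc3ccccc3)c2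
F4 | step 12 | (2S,3S)-1,4-bis[4-(tert-butyldimethylsilyloxy)phenyl]-2,3-bis(Ar*)butane-1,4-dione | C(c1ccccc1)Oc1ccc(cc1)[C@H]2Oc3cc(OCc4ccccc4)cc([C@@H](C(=O)c1ccc(O[Si](C)(C)C(C)(C)C)cc1)[C@@H](c5cc(OCc7ccccc7)cc6c5[C@H](c5cc(OCc7ccccc7)cc(OCc7ccccc7)c5)[C@@H](c5ccc(OCc7ccccc7)cc5)O6)C(=O)c1ccc(O[Si](C)(C)C(C)(C)C)cc1)c3[C@@H]2c2cc(OCc3ccccc3)cc(OCc3ccccc3)c2
F5 | step 12 | (2S,3S)-1,4-bis(4-hydroxyphenyl)-2,3-bis(Ar*)butane-1,4-dione | C(c1ccccc1)Oc1ccc(cc1)[C@H]2Oc3cc(OCc4ccccc4)cc([C@@H](C(=O)c1ccc(O)cc1)[C@@H](c5cc(OCc7ccccc7)cc6c5[C@H](c5cc(OCc7ccccc7)cc(OCc7ccccc7)c5)[C@@H](c5ccc(OCc7ccccc7)cc5)O6)C(=O)c1ccc(O)cc1)c3[C@@H]2c2cc(OCc3ccccc3)cc(OCc3ccccc3)c2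
F6 | step 14 | (3S,4S,5R)-2,5-bis(4-acetoxyphenyl)-3,4-bis(Ar*)tetrahydrofuran-2-ol, hemiketal as anomers | C(c1ccccc1)Oc1ccc(cc1)[C@H]2Oc3cc(OCc4ccccc4)cc([C@@H]8[C@@H](c5cc(OCc7ccccc7)cc6c5[C@H](c5cc(OCc7ccccc7)cc(OCc7ccccc7)c5)[C@@H](c5ccc(OCc7ccccc7)cc5)O6)[C@H](c1ccc(OC(C)=O)cc1)OC8(O)c1ccc(OC(C)=O)cc1)c3[C@@H]2c2cc(OCc3ccccc3)cc(OCc3ccccc3)c2
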